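**Plan**

- Numbering of the bicyclo[2.2.2]octene core: C1 = bridgehead next to the alkene CH (C6); C2, C3 = the ketone carbons (C2 on C1); C4 = other bridgehead; C5 = alkene carbon carrying the side chain; C7 = CO2H-bearing carbon on C4; C8 = aryl-bearing carbon on C1.
- Enabling feature: the C7 carboxyl and C3 lie 1,3 across C4 and the carboxyl points at the C2–C3 bridge, so C7–C(=O)–O–C3 can be a five-membered lactone. Without that bridge the ring C4–C5–C6–C1–C8–C7 is a cyclohexa-1,3-diene, so C2–C3 can arrive as a vinyl group hung on the carboxyl.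
- Cuts: C5–CH= of the side chain (Heck) and the acid-labile groups; C2=O back to CH2 and C3=O back to the lactone C3–O; C1–C2 and C3–C4 in one intramolecular Diels–Alder step; enol triflate and vinyl ester back to an enone acid; the cyclohexene back to caffeic acid and butadiene.
- Forward: cyclohexene ring by auxiliary Diels–Alder; iodolactonisation puts oxygen on C5; enone acid, vinyl ester, C5 dienyl triflate; the second carbocycle and the γ-lactone then close together; lactone to ketone to 2,3-dione; Heck coupling joins the danshensu acrylate; acid removes both ketals and the tert-butyl ester.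
- Stereochemistry: C7 and C8 (trans) from the (S)-4-benzyloxazolidinone-controlled Diels–Alder; C1 and C4 relayed from C7 by the two-atom tether; the lactate centre bought as (R)-danshensu; the side-chain alkene E from the Heck step.

Key step: step 10

Remark: Ar = 2,2-dimethyl-1,3-benzodioxol-5-yl; locants C1–C8 are those defined above.
Assumption: (R)-danshensu is used as the free acid (from its commercial sodium salt by acidification); keto acids 20 and 21 may rest partly as cyclic hydroxy-lactone tautomers that react through the open form.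

**Route**

Step 1
Reactants: 1 caffeic acid
Product: 2 (E)-3-Ar-prop-2-enoic acid
Conditions: 2,2-dimethoxypropane, TsOH·H2O (cat.), benzene, reflux, Soxhlet with CaCl2 (removal of MeOH)
Reagents that add atoms: 2,2-dimethoxypropane COC(C)(C)OC
Why: Acid-catalysed ketal exchange (catechol acetonide formation) is driven by removal of methanol and should leave the carboxylic acid free; no stereocentre is formed.

Step 2
Reactants: 2 (E)-3-Ar-prop-2-enoic acid; 3 (S)-4-benzyl-1,3-oxazolidin-2-one
Product: 5 (S)-4-benzyl-3-[(E)-3-Ar-prop-2-enoyl]-1,3-oxazolidin-2-one, via mixed pivalic anhydride 4 (not isolated)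
Conditions: t-BuCOCl, Et3N, THF, −20 °C; then LiCl, 3, −20 °C → rt
Reagents that add atoms: none
Why: N-Acylation of the oxazolidinone through the mixed pivalic anhydride with LiCl activation is the standard entry to enoyl imides and keeps the E-alkene; no new stereocentre.

Step 3
Reactants: 5 (S)-4-benzyl-3-[(E)-3-Ar-prop-2-enoyl]-1,3-oxazolidin-2-one; 6 buta-1,3-diene
Product: 7 (S)-4-benzyl-3-{[(1S,6S)-6-Ar-cyclohex-3-en-1-yl]carbonyl}-1,3-oxazolidin-2-one
Conditions: Et2AlCl (1.5 equiv), buta-1,3-diene (excess), CH2Cl2, −30 → 0 °C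
Reagents that add atoms: none
Why: Auxiliary-controlled (Evans-type) Lewis acid-promoted Diels–Alder reaction: in the Et2AlCl-chelated s-cis imide the benzyl group screens one face, so butadiene should add to the other face and set C7 and C8 as (S,S), their trans relation following from the E-alkene.

Step 4
Reactants: 7 (S)-4-benzyl-3-{[(1S,6S)-6-Ar-cyclohex-3-en-1-yl]carbonyl}-1,3-oxazolidin-2-one
Product: 9 (1S,6S)-6-Ar-cyclohex-3-ene-1-carboxylic acid, via lithium peroxycarboxylate 8 (not isolated)
Conditions: LiOH·H2O, 30% H2O2, THF/H2O, 0 °C; then aq. Na2SO3; 1 M HCl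
Reagents that add atoms: hydrogen peroxide OO
Why: Hydroperoxide attacks the exocyclic imide carbonyl selectively (LiOOH auxiliary cleavage) and sulfite reduces the peracid salt, so the acid should be freed without touching C7, C8 or the ring alkene.

Step 5
Reactants: 9 (1S,6S)-6-Ar-cyclohex-3-ene-1-carboxylic acid
Product: 10 (1S,2S,4R,5R)-2-Ar-4-iodo-6-oxabicyclo[3.2.1]octan-7-one
Conditions: I2, KI, NaHCO3, H2O/CH2Cl2, 0 °C → rt, dark
Reagents that add atoms: iodine II
Why: Iodolactonisation: the C7 carboxylate opens the iodonium ion of the C5=C6 alkene at its γ-carbon C5 (five-membered lactone, anti addition), which places oxygen on C5 cis to the carboxyl and iodine on C6 trans to it.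

Step 6
Reactants: 10 (1S,2S,4R,5R)-2-Ar-4-iodo-6-oxabicyclo[3.2.1]octan-7-one
Product: 11 (1S,2S,5R)-2-Ar-6-oxabicyclo[3.2.1]oct-3-en-7-one
Conditions: DBU, toluene, 80 °C
Reagents that add atoms: none
Why: E2 dehydroiodination with an amidine base: only the C1 hydrogen is antiperiplanar to the axial iodide, so the alkene should form as C6=C1 and leave an allylic lactone.

Step 7
Reactants: 11 (1S,2S,5R)-2-Ar-6-oxabicyclo[3.2.1]oct-3-en-7-one
Product: 13 (1S,6S)-6-Ar-3-oxocyclohex-4-ene-1-carboxylic acid, via tetrabutylammonium hydroxy-carboxylate 12 (not isolated)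
Conditions: aq. Bu4NOH (1.05 equiv), THF, 0 °C; concentrate, toluene azeotrope; then Pr4N[RuO4] (5 mol%), N-methylmorpholine N-oxide, 4 Å MS, CH2Cl2, rt; 1 M HCl
Reagents that add atoms: tetrabutylammonium hydroxide CCCC[N+](CCCC)(CCCC)CCCC.[OH-]
Why: Saponification of the allylic lactone followed by Ley–Griffith oxidation of the liberated allylic alcohol on the carboxylate salt should give the C5 enone; the C5 stereocentre is removed and C7 and C8 are not touched.

Step 8
Reactants: 13 (1S,6S)-6-Ar-3-oxocyclohex-4-ene-1-carboxylic acid; 14 vinyl acetate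
Product: 15 vinyl (1S,6S)-6-Ar-3-oxocyclohex-4-ene-1-carboxylate
Conditions: Pd(OAc)2 (5 mol%), KOH (10 mol%), vinyl acetate (solvent), rt
Reagents that add atoms: none
Why: Palladium diacetate-catalysed transvinylation transfers the vinyl group of vinyl acetate to the substrate carboxylate under nearly neutral conditions, so the enone and the C7 centre should stay intact.

Step 9
Reactants: 15 vinyl (1S,6S)-6-Ar-3-oxocyclohex-4-ene-1-carboxylate
Product: 17 vinyl (1R,6S)-6-Ar-3-[(trifluoromethanesulfonyl)oxy]cyclohexa-2,4-diene-1-carboxylate (trans), via lithium dienolate 16 (not isolated)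
Conditions: LiN(iPr)2 (1.05 equiv), THF, −78 °C; then N-(5-chloropyridin-2-yl)bis(trifluoromethanesulfonyl)imide (Comins' reagent), −78 → −40 °C
Reagents that add atoms: N-(5-chloropyridin-2-yl)bis(trifluoromethanesulfonyl)imide O=S(=O)(N(c1ccc(Cl)cn1)S(=O)(=O)C(F)(F)F)C(F)(F)F
Why: Kinetic α′-deprotonation of the enone at C4 gives the cross-conjugated dienolate, whose O-triflation should yield the 2-triflyloxy-1,3-diene C4=C5(OTf)–C6=C1; at −78 °C the hindered amide base should spare the vinyl ester and C7–H (the descriptor at C7 changes by priority only).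

Step 10
Reactants: 17 vinyl (1R,6S)-6-Ar-3-[(trifluoromethanesulfonyl)oxy]cyclohexa-2,4-diene-1-carboxylate
Product: 18 tricyclic lactone triflate (γ-lactone C7–C(=O)–O–C3; C2 = CH2; OTf on C5; Ar on C8 syn to C5=C6)
Conditions: degassed toluene (5 mM), BHT (cat.), sealed tube, 180 °C
Reagents that add atoms: none
Why: Proposed new method: the vinyl group carried by the C7 carboxyl should add across C4=C5–C6=C1 in a thermal, concerted, suprafacial [4+2] that forms C1–C2 and C3–C4; an enol ester tethered through its own acyl carbon has not been used in this way, the closest known reaction type being the intramolecular Diels–Alder closure of cyclohexa-2,4-dienyl systems that carry a two-atom ester or ether tether on the sp3 carbon next to the diene (o-quinol acrylates, allyl ethers of masked o-benzoquinones), which gives the same fused five-membered ring. The two carbocyclic rings of the bicyclo[2.2.2]octene arise by bridging addition across the 1,4-termini of the cyclic diene, and the γ-lactone closes in the fused mode because the two-atom C(=O)–O link lets the oxygen-bearing carbon C3 reach only C4, once the ester has turned into its less favoured s-E rotamer (hence heat and high dilution). C1 and C4 are set by the diene face, which the tether fixes as the face carrying the C7 carbonyl, and C3 is set by the tether itself, its oxygen having to stay cis to the C7–C8 bridge. The step needs regioselectivity (C3 to C4, not to C1) and facial selectivity, and both follow from the short link together with the trans C7/C8 pair, which puts the aryl group on the far face and hence under the C5=C6 alkene. The C5 triflate is a weak π-donor, so the largest diene coefficient lies on C4 and matches the oxygen-bearing C3 of the enol ester, which is why a triflate and not an acceptor such as formyl is carried at C5 (it also keeps C7–H from becoming vinylogously acidic and serves later as the coupling handle).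

Step 11
Reactants: 18 tricyclic lactone triflate
Product: 20 keto acid (C3=O; C2 = CH2; OTf on C5; C7–CO2H syn to the C2–C3 bridge; Ar on C8 syn to C5=C6), via tetrabutylammonium hydroxy-carboxylate 19 (not isolated)
Conditions: aq. Bu4NOH (1.1 equiv), THF, 0 °C; concentrate, toluene azeotrope; then Pr4N[RuO4] (5 mol%), N-methylmorpholine N-oxide, 4 Å MS, CH2Cl2, rt; cold 1 M HCl
Reagents that add atoms: tetrabutylammonium hydroxide CCCC[N+](CCCC)(CCCC)CCCC.[OH-]
Why: The strained γ-lactone is saponified and the C3 alcohol is oxidised (Ley–Griffith oxidation) while the carboxyl is still a salt, so the lactone cannot close again; the C3 stereocentre is removed and the alkenyl triflate and C7 should not be affected.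

Step 12
Reactants: 20 keto acid
Product: 21 2,3-dione acid (as 20 with C2=O)
Conditions: SeO2 (2 equiv), 1,4-dioxane (1% H2O), 90 °C, dark
Reagents that add atoms: selenium dioxide O=[Se]=O
Why: Riley oxidation: the C3 ketone can enolise only toward C2 (C4 is a bridgehead), so selenium dioxide should convert the C2 methylene into the second ketone without touching a stereocentre.

Step 13
Reactants: 22 (R)-danshensu
Product: 24 (R)-3-Ar-2-hydroxypropanoic acid, via dioxolanone bis-acetonide 23 (not isolated)
Conditions: 2,2-dimethoxypropane, TsOH·H2O (cat.), benzene, reflux, Soxhlet with CaCl2; concentrate; then LiOH, THF/H2O, 0 °C; 1 M HCl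
Reagents that add atoms: 2,2-dimethoxypropane COC(C)(C)OC; lithium hydroxide [Li+].[OH-]
Why: Ketal exchange protects the catechol and transiently ties the α-hydroxy acid up as a dioxolanone, which cold hydroxide alone should open (lactone-type hydrolysis); the (R) centre is not involved.

Step 14
Reactants: 24 (R)-3-Ar-2-hydroxypropanoic acid
Product: 25 tert-butyl (R)-3-Ar-2-hydroxypropanoate
Conditions: tert-butyl 2,2,2-trichloroacetimidate (2 equiv), CH2Cl2/cyclohexane, rt
Reagents that add atoms: tert-butyl 2,2,2-trichloroacetimidate CC(C)(C)OC(=N)C(Cl)(Cl)Cl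
Why: The trichloroacetimidate is protonated by the carboxylic acid itself and should tert-butylate only the carboxyl (imidate esterification), leaving the secondary alcohol free.

Step 15
Reactants: 25 tert-butyl (R)-3-Ar-2-hydroxypropanoate; 26 acryloyl chloride
Product: 27 tert-butyl (R)-2-(acryloyloxy)-3-Ar-propanoate
Conditions: Et3N, CH2Cl2, −20 → 0 °C
Reagents that add atoms: none
Why: O-Acylation of the secondary alcohol with the acid chloride under amine base (esterification) at low temperature should not epimerise the α-centre.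

Step 16
Reactants: 21 2,3-dione acid; 27 tert-butyl (R)-2-(acryloyloxy)-3-Ar-propanoate
Product: 28 bis(acetonide) tert-butyl ester of yunnaneic acid C
Conditions: Pd(OAc)2 (5 mol%), P(o-tol)3 (10 mol%), Et3N, DMF, 60 °C, dark
Reagents that add atoms: none
Why: Mizoroki–Heck reaction of the alkenyl triflate with the acrylate (oxidative addition, syn insertion, syn β-hydride elimination) should give the E-dienoate at C5; the non-enolisable dione and all stereocentres are spectators.

Step 17
Reactants: 28 bis(acetonide) tert-butyl ester of yunnaneic acid C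
Product: 29 yunnaneic acid C
Conditions: CF3CO2H/H2O (9:1), 0 °C → rt
Reagents that add atoms: none
Why: Acidolysis should cleave both catechol isopropylidene ketals and the tert-butyl ester in one operation (global deprotection), the dienoate ester, the dione and the stereocentres being stable to aqueous acid.

**Compound list**

1 | caffeic acid | O=C(O)/C=C/c1ccc(O)c(O)c1 | starting material
2 | (E)-3-(2,2-dimethyl-1,3-benzodioxol-5-yl)prop-2-enoic acid | O=C(O)/C=C/c1ccc2OC(C)(C)Oc2c1 | intermediate
3 | (S)-4-benzyl-1,3-oxazolidin-2-one | O=C1OC[C@H](Cc2ccccc2)N1 | starting material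
4 | mixed anhydride of 2 with pivalic acid | CC(C)(C)C(=O)OC(=O)/C=C/c1ccc2OC(C)(C)Oc2c1 | intermediate (not isolated)
5 | (S)-4-benzyl-3-[(E)-3-Ar-prop-2-enoyl]-1,3-oxazolidin-2-one | O=C1OC[C@H](Cc2ccccc2)N1C(=O)/C=C/c1ccc2OC(C)(C)Oc2c1 | intermediate
6 | buta-1,3-diene | C=CC=C | starting material
7 | (S)-4-benzyl-3-{[(1S,6S)-6-Ar-cyclohex-3-en-1-yl]carbonyl}-1,3-oxazolidin-2-one | O=C1OC[C@H](Cc2ccccc2)N1C(=O)[C@H]1CC=CC[C@@H]1c1ccc2OC(C)(C)Oc2c1 | intermediate
8 | lithium (1S,6S)-6-Ar-cyclohex-3-ene-1-peroxycarboxylate | [Li+].[O-]OC(=O)[C@H]1CC=CC[C@@H]1c1ccc2OC(C)(C)Oc2c1 | intermediate (not isolated)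
9 | (1S,6S)-6-Ar-cyclohex-3-ene-1-carboxylic acid | OC(=O)[C@H]1CC=CC[C@@H]1c1ccc2OC(C)(C)Oc2c1 | intermediate
10 | (1S,2S,4R,5R)-2-Ar-4-iodo-6-oxabicyclo[3.2.1]octan-7-one | O=C1O[C@@H]2C[C@H]1[C@@H](c3ccc4OC(C)(C)Oc4c3)C[C@H]2I | intermediate
11 | (1S,2S,5R)-2-Ar-6-oxabicyclo[3.2.1]oct-3-en-7-one | O=C1O[C@@H]2C[C@H]1[C@@H](c3ccc4OC(C)(C)Oc4c3)C=C2 | intermediate
12 | tetrabutylammonium (1S,3R,6S)-6-Ar-3-hydroxycyclohex-4-ene-1-carboxylate | [O-]C(=O)[C@H]1C[C@@H](O)C=C[C@@H]1c1ccc2OC(C)(C)Oc2c1.CCCC[N+](CCCC)(CCCC)CCCC | intermediate (not isolated)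
13 | (1S,6S)-6-Ar-3-oxocyclohex-4-ene-1-carboxylic acid | OC(=O)[C@H]1CC(=O)C=C[C@@H]1c1ccc2OC(C)(C)Oc2c1 | intermediate
14 | vinyl acetate | CC(=O)OC=C | starting material
15 | vinyl (1S,6S)-6-Ar-3-oxocyclohex-4-ene-1-carboxylate | C=COC(=O)[C@H]1CC(=O)C=C[C@@H]1c1ccc2OC(C)(C)Oc2c1 | intermediate
16 | lithium dienolate of 15 (C4=C5–OLi) | C=COC(=O)[C@H]1C=C([O-])C=C[C@@H]1c1ccc2OC(C)(C)Oc2c1.[Li+] | intermediate (not isolated)
17 | vinyl (1R,6S)-6-Ar-3-[(trifluoromethanesulfonyl)oxy]cyclohexa-2,4-diene-1-carboxylate (trans; precursor of the key step) | C=COC(=O)[C@H]1C=C(OS(=O)(=O)C(F)(F)F)C=C[C@@H]1c1ccc2OC(C)(C)Oc2c1 | intermediate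
18 | tricyclic lactone triflate (γ-lactone C7–C(=O)–O–C3; C2 = CH2; OTf on C5; Ar on C8 syn to C5=C6; product of the key step) | O=S(=O)(OC1=C[C@H]2C[C@H](OC3=O)[C@@H]1[C@H]3[C@H]2c1ccc2OC(C)(C)Oc2c1)C(F)(F)F | intermediate
19 | tetrabutylammonium salt of the C3-hydroxy C7-carboxylate from 18 | O=S(=O)(OC1=C[C@H]2C[C@H](O)[C@@H]1[C@H](C(=O)[O-])[C@H]2c1ccc2OC(C)(C)Oc2c1)C(F)(F)F.CCCC[N+](CCCC)(CCCC)CCCC | intermediate (not isolated)
20 | keto acid (C3=O; C2 = CH2; OTf on C5) | O=S(=O)(OC1=C[C@H]2CC(=O)[C@@H]1[C@H](C(=O)O)[C@H]2c1ccc2OC(C)(C)Oc2c1)C(F)(F)F | intermediate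
21 | 2,3-dione acid (OTf on C5) | O=S(=O)(OC1=C[C@H]2C(=O)C(=O)[C@@H]1[C@H](C(=O)O)[C@H]2c1ccc2OC(C)(C)Oc2c1)C(F)(F)F | intermediate
22 | (R)-danshensu, (R)-3-(3,4-dihydroxyphenyl)lactic acid | O[C@H](Cc1ccc(O)c(O)c1)C(=O)O | starting material
23 | (R)-5-[(2,2-dimethyl-1,3-benzodioxol-5-yl)methyl]-2,2-dimethyl-1,3-dioxolan-4-one | CC1(C)OC(=O)[C@@H](Cc2ccc3OC(C)(C)Oc3c2)O1 | intermediate (not isolated)
24 | (R)-3-Ar-2-hydroxypropanoic acid | O[C@H](Cc1ccc2OC(C)(C)Oc2c1)C(=O)O | intermediate
25 | tert-butyl (R)-3-Ar-2-hydroxypropanoate | O[C@H](Cc1ccc2OC(C)(C)Oc2c1)C(=O)OC(C)(C)C | intermediate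
26 | acryloyl chloride | C=CC(=O)Cl | starting material
27 | tert-butyl (R)-2-(acryloyloxy)-3-Ar-propanoate | C=CC(=O)O[C@H](Cc1ccc2OC(C)(C)Oc2c1)C(=O)OC(C)(C)C | intermediate
28 | bis(acetonide) tert-butyl ester of yunnaneic acid C | O=C(/C=C/C1=C[C@H]2C(=O)C(=O)[C@@H]1[C@H](C(=O)O)[C@H]2c1ccc2OC(C)(C)Oc2c1)O[C@H](Cc1ccc2OC(C)(C)Oc2c1)C(=O)OC(C)(C)C | intermediate
29 | yunnaneic acid C | O=C(/C=C/C1=C[C@H]2C(=O)C(=O)[C@@H]1[C@H](C(=O)O)[C@H]2c1ccc(O)c(O)c1)O[C@H](Cc1ccc(O)c(O)c1)C(=O)O | target

**Count and risks**

Total: 17 steps (14 in the main line, 3 for the side-chain fragment). Longest linear sequence: 14 steps (steps 1–12, 16, 17).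

Steps most likely to fail:

Step 10 (the labelled step). The cycloaddition may be slower than [1,5]-hydrogen migration, dehydrogenative aromatisation or dimerisation of the diene at the temperature needed, because the dienophile is not activated and the ester must first turn into its s-E rotamer. The fallback uses known chemistry, gives up the tether and brings the C2–C3 unit in at the diol oxidation level. It sets out from 17, which is heated with excess vinylene carbonate (neat, 150 °C, sealed tube) in an intermolecular Diels–Alder reaction that should take place mainly on the diene face opposite the aryl group and give the cyclic carbonate adduct F1. LiOH in THF/H2O then cleaves the carbonate and the vinyl ester to the cis-diol acid F2. Swern-type oxidation of the diol (dimethyl sulfoxide, (CF3CO)2O, then Et3N, CH2Cl2, −78 °C) gives the dione, so the route is rejoined at 21 and compounds 18 and 20 are bypassed; facial selectivity then rests on sterics alone.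

Step 3. The electron-rich β-aryl acryloyl imide may add butadiene too slowly, so that Lewis acid-induced oligomerisation of the diene and opening of the aryl ketal take over. The fallback builds the ring stepwise under the same auxiliary and sets out from 5. Hosomi–Sakurai conjugate allylation (allyltrimethylsilane, TiCl4, CH2Cl2, −78 °C) on the face opposite the benzyl group should give the β-allyl imide F3. Enolisation with NaN(SiMe3)2 and alkylation with allyl iodide, again opposite the benzyl group, should give the α,β-diallyl imide F4. Ring-closing metathesis with the second-generation Grubbs catalyst RuCl2(=CHPh)(H2IMes)(PCy3) closes the cyclohexene and returns to the route at 7.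

Step 12. Enolisation toward C2 may be slow in the strained ketone (which can also rest as its hydroxy-lactone form), and prolonged heating with selenous acid may open the aryl ketal and oxidise the freed catechol. The fallback is a two-step α-oxygenation through the enolate and sets out from 20. LiN(SiMe3)2 (2.2 equiv, THF, −78 °C) forms the carboxylate enolate, which is hydroxylated at C2 with 3-phenyl-2-(phenylsulfonyl)oxaziridine to the α-hydroxy ketone F5 (drawn as the epimer from attack on the alkene side; the centre is lost next). Dess–Martin periodinane then oxidises it to the dione and the route is rejoined at 21.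

Further compounds
F1 | step 10 | vinylene carbonate adduct of 17 (cyclic carbonate on C2/C3 with both oxygens syn to C5=C6; vinyl ester on C7; OTf on C5) | O=S(=O)(OC1=C[C@H]2[C@H]3OC(=O)O[C@H]3[C@@H]1[C@H](C(=O)OC=C)[C@H]2c1ccc2OC(C)(C)Oc2c1)C(F)(F)F
F2 | step 10 | cis-2,3-diol acid (hydroxyls syn to C5=C6; OTf on C5; C7–CO2H) | O=S(=O)(OC1=C[C@H]2[C@@H](O)[C@@H](O)[C@@H]1[C@H](C(=O)O)[C@H]2c1ccc2OC(C)(C)Oc2c1)C(F)(F)F
F3 | step 3 | (S)-4-benzyl-3-[(3S)-3-Ar-hex-5-enoyl]-1,3-oxazolidin-2-one | O=C1OC[C@H](Cc2ccccc2)N1C(=O)C[C@H](CC=C)c1ccc2OC(C)(C)Oc2c1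
F4 | step 3 | (S)-4-benzyl-3-[(2S,3S)-2-allyl-3-Ar-hex-5-enoyl]-1,3-oxazolidin-2-one | O=C1OC[C@H](Cc2ccccc2)N1C(=O)[C@@H](CC=C)[C@H](CC=C)c1ccc2OC(C)(C)Oc2c1
F5 | step 12 | C2-hydroxy C3-keto acid (hydroxyl syn to C5=C6; OTf on C5) | O=S(=O)(OC1=C[C@H]2[C@@H](O)C(=O)[C@@H]1[C@H](C(=O)O)[C@H]2c1ccc2OC(C)(C)Oc2c1)C(F)(F)F
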